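**Retrosynthetic overview**
1. Target 29 ← desilylation and C8 angeloylation of the macrocyclic alcohol 25.
2. 25 ← closure of the ten-membered carbocycle at C7–C8: the samarium ketyl of aldehyde 22 adds to the 3-(acetoxymethyl)butenolide, and acetate loss unveils the exocyclic methylene.
3. Butenolide 20 ← ring-closing metathesis of the acrylate ester of carbinol 15; C5–C6 comes from a Nozaki–Hiyama–Kishi coupling of alkenyl iodide 12 with acrolein.
4. 12 ← catalytic asymmetric alkenylzinc addition (C2–C3) of alkyne 4 (epoxidation/reductive opening of enynol 1) to (Z)-iodoenal 8 (carbomagnesiation of propargyl alcohol).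
5. Ring order: five-membered lactone first, ten-membered carbocycle last.

Assumption: germacrane numbering is used for atom labels (C3 acetate, C6/C7 lactone fusion, C8 angelate, C10 carbinol, C13 exocyclic CH2); compounds 1, 5, 13, 16 and 26 are taken as commercial.

**Step 1**
Reactants: 1 (E)-3-methylpent-2-en-4-yn-1-ol
Product: 2 [(2S,3S)-3-ethynyl-3-methyloxiran-2-yl]methanol
Conditions: Ti(OiPr)4 (10 mol%), L-(+)-diethyl tartrate (12 mol%), tBuOOH, 4 Å sieves, CH2Cl2, −20 °C
Reagents that add atoms: tert-butyl hydroperoxide CC(C)(C)OO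
Why: Sharpless asymmetric epoxidation; with the L-(+)-tartrate the oxygen is delivered to the face that gives the 2S,3S epoxide, which fixes the future C10 oxygen.

**Step 2**
Reactants: 2 [(2S,3S)-3-ethynyl-3-methyloxiran-2-yl]methanol
Product: 3 (3R)-3-methylpent-4-yne-1,3-diol
Conditions: NaAlH2(OCH2CH2OMe)2, THF, −20 → 0 °C
Reagents that add atoms: none
Why: Hydroxyl-directed hydride delivery to C2 of the 2,3-epoxy alcohol (Red-Al opening) gives the 1,3-diol with the tertiary C–O bond (C10, R) untouched; the low temperature keeps the acetylide from being hydroaluminated.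

**Step 3**
Reactants: 3 (3R)-3-methylpent-4-yne-1,3-diol
Product: 4 (3R)-3-methyl-3,5-bis(triethylsilyloxy)pent-1-yne
Conditions: Et3SiOTf (2.5 equiv), 2,6-lutidine, CH2Cl2, −78 → 0 °C
Reagents that add atoms: triethylsilyl triflate CC[Si](CC)(CC)OS(=O)(=O)C(F)(F)F
Why: Silyl triflate silylation protects both the primary and the hindered tertiary propargylic hydroxyl in one operation.

**Step 4**
Reactants: 5 prop-2-yn-1-ol
Product: 7 (Z)-3-iodo-2-methylprop-2-en-1-ol, via alkenylmagnesium alkoxide 6 (not isolated)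
Conditions: MeMgBr (2.5 equiv), CuI (10 mol%), THF, −10 °C → rt; then I2, −10 °C
Reagents that add atoms: methylmagnesium bromide C[Mg]Br; iodine II
Why: Copper-catalysed anti-carbomagnesiation of the propargylic alkoxide (Duboudin reaction) gives the chelated alkenyl Grignard 6, and iodination with retention fixes the Z geometry (iodine cis to CH2OH) that becomes the C4=C5 alkene.

**Step 5**
Reactants: 7 (Z)-3-iodo-2-methylprop-2-en-1-ol
Product: 8 (Z)-3-iodo-2-methylprop-2-enal
Conditions: MnO2, CH2Cl2, rt, dark; used at once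
Reagents that add atoms: none
Why: Neutral allylic oxidation with MnO2 gives the enal without Z/E isomerisation.

**Step 6**
Reactants: 4 (3R)-3-methyl-3,5-bis(triethylsilyloxy)pent-1-yne; 8 (Z)-3-iodo-2-methylprop-2-enal
Product: 12 (1Z,3S,4E,6R)-1-iodo-2,6-dimethyl-6,8-bis(triethylsilyloxy)octa-1,4-dien-3-yl acetate, via alkenylborane 9 (not isolated), via methyl alkenylzinc 10 (not isolated), via zinc alkoxide 11 (not isolated)
Conditions: Cy2BH, toluene, 0 °C → rt; Me2Zn, −78 °C; (−)-MIB (5 mol%), then 8, −78 → −10 °C; then Ac2O, 0 °C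
Reagents that add atoms: acetic anhydride CC(=O)OC(C)=O
Why: Syn-hydroboration gives the E-alkenylborane, boron-to-zinc transmetalation and MIB-catalysed alkenylzinc addition (Oppolzer–Walsh type) attack the Si face of the enal to set C3 as S, and the zinc alkoxide is acetylated in the same flask.

**Step 7**
Reactants: 12 (1Z,3S,4E,6R)-1-iodo-2,6-dimethyl-6,8-bis(triethylsilyloxy)octa-1,4-dien-3-yl acetate; 13 prop-2-enal
Product: 15 (3R,4Z,6S,7E,9R)-3-hydroxy-5,9-dimethyl-9,11-bis(triethylsilyloxy)undeca-1,4,7-trien-6-yl acetate, via alkenylchromium dichloride 14 (not isolated)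
Conditions: CrCl2 (4 equiv), NiCl2 (2 mol%), Kishi oxazoline-sulfonamide ligand (antipode that adds to the Si face of the aldehyde), Et3N, THF, rt
Reagents that add atoms: none
Why: Nozaki–Hiyama–Kishi coupling: zerovalent nickel inserts into the C–I bond with retention of the Z geometry, transmetalation gives the trivalent alkenylchromium 14, and the chiral ligand directs 1,2-addition to acrolein to set C6 (R in this compound, the target's C6 configuration); acetate and silyl ethers are tolerated.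

**Step 8**
Reactants: 16 2-(hydroxymethyl)prop-2-enoic acid
Product: 17 2-(acetoxymethyl)prop-2-enoic acid
Conditions: AcCl, neat, 0 °C → rt; aqueous work-up
Reagents that add atoms: acetyl chloride CC(=O)Cl
Why: O-acetylation of a hydroxy acid with acetyl chloride (as for O-acetylmandelic acid); any mixed anhydride is hydrolysed on work-up.

**Step 9**
Reactants: 15 (3R,4Z,6S,7E,9R)-3-hydroxy-5,9-dimethyl-9,11-bis(triethylsilyloxy)undeca-1,4,7-trien-6-yl acetate; 17 2-(acetoxymethyl)prop-2-enoic acid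
Product: 19 (3R,4Z,6S,7E,9R)-6-acetoxy-5,9-dimethyl-9,11-bis(triethylsilyloxy)undeca-1,4,7-trien-3-yl 2-(acetoxymethyl)prop-2-enoate, via O-acylisourea 18 (not isolated)
Conditions: DCC, DMAP (5 mol%), CH2Cl2, −20 → 0 °C
Reagents that add atoms: none
Why: Steglich esterification of the only free hydroxyl; low temperature and little DMAP suppress amine attack on the allylic acetate of the acrylate.

**Step 10**
Reactants: 19 (3R,4Z,6S,7E,9R)-6-acetoxy-5,9-dimethyl-9,11-bis(triethylsilyloxy)undeca-1,4,7-trien-3-yl 2-(acetoxymethyl)prop-2-enoate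
Product: 20 [(5S)-5-[(1Z,3S,4E,6R)-3-acetoxy-2,6-dimethyl-6,8-bis(triethylsilyloxy)octa-1,4-dienyl]-2-oxo-2,5-dihydrofuran-3-yl]methyl acetate
Conditions: second-generation Grubbs catalyst (5 mol%), toluene (5 mM), 80 °C
Reagents that add atoms: none
Why: Ring-closing metathesis of the terminal vinyl group with the 1,1-disubstituted acrylate forms the butenolide; the trisubstituted alkene and the disubstituted alkene next to the quaternary silyloxy carbon are too hindered to compete.

**Step 11**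
Reactants: 20 [(5S)-5-[(1Z,3S,4E,6R)-3-acetoxy-2,6-dimethyl-6,8-bis(triethylsilyloxy)octa-1,4-dienyl]-2-oxo-2,5-dihydrofuran-3-yl]methyl acetate
Product: 22 [(5S)-5-[(1Z,3S,4E,6R)-3-acetoxy-2,6-dimethyl-8-oxo-6-(triethylsilyloxy)octa-1,4-dienyl]-2-oxo-2,5-dihydrofuran-3-yl]methyl acetate, via alkoxysulfonium chloride 21 (not isolated)
Conditions: (COCl)2, DMSO, CH2Cl2, −78 °C; iPr2NEt, −78 → −40 °C; pH 7 buffer
Reagents that add atoms: none
Why: Under Swern conditions a primary triethylsilyl ether is cleaved and oxidised directly to the aldehyde while the tertiary silyl ether survives; cold hindered base protects the acidic C6–H of the butenolide.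

**Step 12**
Reactants: 22 [(5S)-5-[(1Z,3S,4E,6R)-3-acetoxy-2,6-dimethyl-8-oxo-6-(triethylsilyloxy)octa-1,4-dienyl]-2-oxo-2,5-dihydrofuran-3-yl]methyl acetate
Product: 25 (1E,3S,4Z,6S,7S,8R,10R)-3-acetoxy-8-hydroxy-10-(triethylsilyloxy)germacra-1,4,11(13)-trien-12,6-olide, via samarium ketyl 23 (not isolated), via samarium enolate 24 (not isolated)
Conditions: SmI2 (2.2 equiv), THF (2 mM, slow addition of 22), −78 → −20 °C, no proton source; pH 7 buffer at −20 °C
Reagents that add atoms: none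
Why: Proposed new method: SmI2 reduces only the aldehyde to ketyl 23, whose carbon radical adds 10-exo to C7 of the butenolide on the face anti to the C5 substituent at C6 (setting 7S, trans-lactone) with the samarium-bound oxygen antiperiplanar to C11 (predicted to set 8R), and a second electron gives enolate 24, which expels acetate to form the exocyclic methylene; the closest known chemistry is the Molander-type SmI2 ketyl–olefin cyclisation onto unsaturated esters (up to eight-membered carbocycles), anti-selective radical conjugate addition to 5-substituted butenolides and β-acetoxy elimination from samarium enolates.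

**Step 13**
Reactants: 25 (1E,3S,4Z,6S,7S,8R,10R)-3-acetoxy-8-hydroxy-10-(triethylsilyloxy)germacra-1,4,11(13)-trien-12,6-olide; 26 (Z)-2-methylbut-2-enoic acid
Product: 28 (1E,3S,4Z,6S,7S,8R,10R)-3-acetoxy-8-[(Z)-2-methylbut-2-enoyloxy]-10-(triethylsilyloxy)germacra-1,4,11(13)-trien-12,6-olide, via mixed anhydride 27 (not isolated)
Conditions: 26, 2,4,6-trichlorobenzoyl chloride, Et3N, toluene, rt; then 25, 75 °C
Reagents that add atoms: none
Why: Yamaguchi mixed-anhydride esterification without DMAP acylates the secondary C8 hydroxyl with retention and is the established way to make angelates without isomerisation to the tiglate.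

**Step 14**
Reactants: 28 (1E,3S,4Z,6S,7S,8R,10R)-3-acetoxy-8-[(Z)-2-methylbut-2-enoyloxy]-10-(triethylsilyloxy)germacra-1,4,11(13)-trien-12,6-olide
Product: 29 (1E,3S,4Z,6S,7S,8R,10R)-3-acetoxy-10-hydroxy-8-[(Z)-2-methylbut-2-enoyloxy]germacra-1,4,11(13)-trien-12,6-olide (target)
Conditions: HF·pyridine, pyridine, THF, 0 °C
Reagents that add atoms: none
Why: Buffered fluoride desilylation frees the tertiary C10 hydroxyl without touching the esters, the methylene lactone or the bis-allylic acetate.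

**Compound list**
1 | (E)-3-methylpent-2-en-4-yn-1-ol | OC/C=C(\C)C#C | starting material
2 | [(2S,3S)-3-ethynyl-3-methyloxiran-2-yl]methanol | C#C[C@]1(C)O[C@H]1CO | intermediate
3 | (3R)-3-methylpent-4-yne-1,3-diol | C#C[C@](C)(O)CCO | intermediate
4 | (3R)-3-methyl-3,5-bis(triethylsilyloxy)pent-1-yne | C#C[C@](C)(O[Si](CC)(CC)CC)CCO[Si](CC)(CC)CC | intermediate
5 | prop-2-yn-1-ol | C#CCO | starting material
6 | (Z)-alkenylmagnesium bromide of the bromomagnesium alkoxide of 2-methylprop-2-en-1-ol | Br[Mg]OC/C(C)=C\[Mg]Br | intermediate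
7 | (Z)-3-iodo-2-methylprop-2-en-1-ol | OC/C(C)=C\I | intermediate
8 | (Z)-3-iodo-2-methylprop-2-enal | O=C/C(C)=C\I | intermediate
9 | dicyclohexyl[(1E,3R)-3-methyl-3,5-bis(triethylsilyloxy)pent-1-enyl]borane | C1CCCCC1B(/C=C/[C@](C)(O[Si](CC)(CC)CC)CCO[Si](CC)(CC)CC)C1CCCCC1 | intermediate
10 | methyl[(1E,3R)-3-methyl-3,5-bis(triethylsilyloxy)pent-1-enyl]zinc | C[Zn]/C=C/[C@](C)(O[Si](CC)(CC)CC)CCO[Si](CC)(CC)CC | intermediate
11 | methylzinc (1Z,3S,4E,6R)-1-iodo-2,6-dimethyl-6,8-bis(triethylsilyloxy)octa-1,4-dien-3-olate | I/C=C(/C)[C@@H](O[Zn]C)/C=C/[C@](C)(O[Si](CC)(CC)CC)CCO[Si](CC)(CC)CC | intermediate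
12 | (1Z,3S,4E,6R)-1-iodo-2,6-dimethyl-6,8-bis(triethylsilyloxy)octa-1,4-dien-3-yl acetate | I/C=C(/C)[C@@H](OC(C)=O)/C=C/[C@](C)(O[Si](CC)(CC)CC)CCO[Si](CC)(CC)CC | intermediate
13 | prop-2-enal (acrolein) | C=CC=O | starting material
14 | [(1Z,3S,4E,6R)-3-acetoxy-2,6-dimethyl-6,8-bis(triethylsilyloxy)octa-1,4-dienyl]chromium dichloride | Cl[Cr](Cl)/C=C(/C)[C@@H](OC(C)=O)/C=C/[C@](C)(O[Si](CC)(CC)CC)CCO[Si](CC)(CC)CC | intermediate
15 | (3R,4Z,6S,7E,9R)-3-hydroxy-5,9-dimethyl-9,11-bis(triethylsilyloxy)undeca-1,4,7-trien-6-yl acetate | C=C[C@@H](O)/C=C(/C)[C@@H](OC(C)=O)/C=C/[C@](C)(O[Si](CC)(CC)CC)CCO[Si](CC)(CC)CC | intermediate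
16 | 2-(hydroxymethyl)prop-2-enoic acid | OCC(=C)C(=O)O | starting material
17 | 2-(acetoxymethyl)prop-2-enoic acid | CC(=O)OCC(=C)C(=O)O | intermediate
18 | O-[2-(acetoxymethyl)prop-2-enoyl]-N,N'-dicyclohexylisourea | CC(=O)OCC(=C)C(=O)OC(=NC1CCCCC1)NC1CCCCC1 | intermediate
19 | (3R,4Z,6S,7E,9R)-6-acetoxy-5,9-dimethyl-9,11-bis(triethylsilyloxy)undeca-1,4,7-trien-3-yl 2-(acetoxymethyl)prop-2-enoate | C=C[C@@H](OC(=O)C(=C)COC(C)=O)/C=C(/C)[C@@H](OC(C)=O)/C=C/[C@](C)(O[Si](CC)(CC)CC)CCO[Si](CC)(CC)CC | intermediate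
20 | [(5S)-5-[(1Z,3S,4E,6R)-3-acetoxy-2,6-dimethyl-6,8-bis(triethylsilyloxy)octa-1,4-dienyl]-2-oxo-2,5-dihydrofuran-3-yl]methyl acetate | CC(=O)OCC1=C[C@@H](OC1=O)/C=C(/C)[C@@H](OC(C)=O)/C=C/[C@](C)(O[Si](CC)(CC)CC)CCO[Si](CC)(CC)CC | intermediate
21 | dimethylsulfonium chloride O-bound to the primary oxygen of desilylated 20 | CC(=O)OCC1=C[C@@H](OC1=O)/C=C(/C)[C@@H](OC(C)=O)/C=C/[C@](C)(O[Si](CC)(CC)CC)CCO[S+](C)C.[Cl-] | intermediate
22 | [(5S)-5-[(1Z,3S,4E,6R)-3-acetoxy-2,6-dimethyl-8-oxo-6-(triethylsilyloxy)octa-1,4-dienyl]-2-oxo-2,5-dihydrofuran-3-yl]methyl acetate | CC(=O)OCC1=C[C@@H](OC1=O)/C=C(/C)[C@@H](OC(C)=O)/C=C/[C@](C)(O[Si](CC)(CC)CC)CC=O | intermediate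
23 | diiodosamarium ketyl radical of aldehyde 22 | CC(=O)OCC1=C[C@@H](OC1=O)/C=C(/C)[C@@H](OC(C)=O)/C=C/[C@](C)(O[Si](CC)(CC)CC)C[CH]O[Sm](I)I | intermediate
24 | cyclised bis(diiodosamarium) lactone enolate/C8 alkoxide, C13 acetate still in place | CC(=O)OCC1=C(O[Sm](I)I)O[C@H]2/C=C(/C)[C@@H](OC(C)=O)/C=C/[C@](C)(O[Si](CC)(CC)CC)C[C@@H](O[Sm](I)I)[C@H]12 | intermediate
25 | (1E,3S,4Z,6S,7S,8R,10R)-3-acetoxy-8-hydroxy-10-(triethylsilyloxy)germacra-1,4,11(13)-trien-12,6-olide | C=C1C(=O)O[C@H]2/C=C(/C)[C@@H](OC(C)=O)/C=C/[C@](C)(O[Si](CC)(CC)CC)C[C@@H](O)[C@H]12 | intermediate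
26 | (Z)-2-methylbut-2-enoic acid (angelic acid) | C/C=C(/C)C(=O)O | starting material
27 | (Z)-2-methylbut-2-enoic 2,4,6-trichlorobenzoic anhydride | C/C=C(/C)C(=O)OC(=O)c1c(Cl)cc(Cl)cc1Cl | intermediate
28 | (1E,3S,4Z,6S,7S,8R,10R)-3-acetoxy-8-[(Z)-2-methylbut-2-enoyloxy]-10-(triethylsilyloxy)germacra-1,4,11(13)-trien-12,6-olide | C=C1C(=O)O[C@H]2/C=C(/C)[C@@H](OC(C)=O)/C=C/[C@](C)(O[Si](CC)(CC)CC)C[C@@H](OC(=O)/C(C)=C\C)[C@H]12 | intermediate
29 | (1E,3S,4Z,6S,7S,8R,10R)-3-acetoxy-10-hydroxy-8-[(Z)-2-methylbut-2-enoyloxy]germacra-1,4,11(13)-trien-12,6-olide | C=C1C(=O)O[C@H]2/C=C(/C)[C@@H](OC(C)=O)/C=C/[C@](C)(O)C[C@@H](OC(=O)/C(C)=C\C)[C@H]12 | target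

**Totals**
Total step count: 14. Longest linear sequence: 11 steps (steps 1, 2, 3, 6, 7, 9, 10, 11, 12, 13, 14).

**Three steps most likely to fail**

Step 12 (ketyl–olefin closure of the ten-membered ring). The ring closure may lose to pinacol coupling or simple reduction, and the C8 configuration rests on a transition-state argument, not on precedent. The fallback sets out from 15 and comes back at 25. Carbinol 15 is esterified with 2-(bromomethyl)prop-2-enoic acid (DCC) to give the bromomethyl acrylate F1. Ring-closing metathesis then gives the 3-(bromomethyl)butenolide F2, and the same oxidative desilylation gives the bromo aldehyde F3. F3 is closed with CrCl2 in THF/DMF at high dilution: the allylic bromide is reduced through the allyl radical to an allylchromium species, which adds through C7 to the C8 aldehyde in a cyclic transition state and delivers the exocyclic methylene and the C7–C8 bond of 25 by an organometallic instead of a ketyl pathway.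

Step 7 (ligand-controlled Nozaki–Hiyama–Kishi coupling). Facial control at C6 with acrolein may be modest, since the remote C3 centre gives no help. The fallback sets out from 12 and comes back at 15. The alkenyl iodide is formylated with CO and Bu3SnH under Pd(PPh3)4 to the (Z)-enal F4. Divinylzinc (from CH2=CHMgBr and ZnCl2) is then added under (+)-MIB catalysis, which attacks the Re face of the enal and gives 15 with catalyst-controlled C6 configuration by the same zinc chemistry that sets C3.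

Step 10 (ring-closing metathesis). The ruthenium alkylidene at C7 could instead close onto the C1=C2 alkene to give a cyclohexa-1,4-diene and cut off the western chain. The fallback sets out from 7 and comes back at 20; it builds the butenolide before the C1=C2 alkene exists. Alcohol 7 is silylated (tBuMe2SiCl, imidazole) to the silyl ether F5. F5 is coupled with 13 under the step 7 conditions to give carbinol F6, which is esterified with 17 to the acrylate F7. Metathesis of F7 gives butenolide F8, where no competing alkene is present. HF·pyridine gives the allylic alcohol F9 and MnO2 gives the (Z)-enal F10. Alkenylzinc 10 is then added to F10 under (−)-MIB catalysis with an Ac2O quench, which gives 20 directly.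

**Further compounds**
F1 | step 12 | (3R,4Z,6S,7E,9R)-6-acetoxy-5,9-dimethyl-9,11-bis(triethylsilyloxy)undeca-1,4,7-trien-3-yl 2-(bromomethyl)prop-2-enoate | C=C[C@@H](OC(=O)C(=C)CBr)/C=C(/C)[C@@H](OC(C)=O)/C=C/[C@](C)(O[Si](CC)(CC)CC)CCO[Si](CC)(CC)CC
F2 | step 12 | (1Z,3S,4E,6R)-1-[(2S)-4-(bromomethyl)-5-oxo-2,5-dihydrofuran-2-yl]-2,6-dimethyl-6,8-bis(triethylsilyloxy)octa-1,4-dien-3-yl acetate | BrCC1=C[C@@H](OC1=O)/C=C(/C)[C@@H](OC(C)=O)/C=C/[C@](C)(O[Si](CC)(CC)CC)CCO[Si](CC)(CC)CC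
F3 | step 12 | (1Z,3S,4E,6R)-1-[(2S)-4-(bromomethyl)-5-oxo-2,5-dihydrofuran-2-yl]-2,6-dimethyl-8-oxo-6-(triethylsilyloxy)octa-1,4-dien-3-yl acetate | BrCC1=C[C@@H](OC1=O)/C=C(/C)[C@@H](OC(C)=O)/C=C/[C@](C)(O[Si](CC)(CC)CC)CC=O
F4 | step 7 | (2Z,4S,5E,7R)-3,7-dimethyl-1-oxo-7,9-bis(triethylsilyloxy)nona-2,5-dien-4-yl acetate | O=C/C=C(/C)[C@@H](OC(C)=O)/C=C/[C@](C)(O[Si](CC)(CC)CC)CCO[Si](CC)(CC)CC
F5 | step 10 | tert-butyl{[(Z)-3-iodo-2-methylprop-2-enyl]oxy}dimethylsilane | CC(C)(C)[Si](C)(C)OC/C(C)=C\I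
F6 | step 10 | (3R,4Z)-6-(tert-butyldimethylsilyloxy)-5-methylhexa-1,4-dien-3-ol | C=C[C@@H](O)/C=C(/C)CO[Si](C)(C)C(C)(C)C
F7 | step 10 | (3R,4Z)-6-(tert-butyldimethylsilyloxy)-5-methylhexa-1,4-dien-3-yl 2-(acetoxymethyl)prop-2-enoate | C=C[C@@H](OC(=O)C(=C)COC(C)=O)/C=C(/C)CO[Si](C)(C)C(C)(C)C
F8 | step 10 | [(5S)-5-[(Z)-3-(tert-butyldimethylsilyloxy)-2-methylprop-1-enyl]-2-oxo-2,5-dihydrofuran-3-yl]methyl acetate | CC(=O)OCC1=C[C@@H](OC1=O)/C=C(/C)CO[Si](C)(C)C(C)(C)C
F9 | step 10 | [(5S)-5-[(Z)-3-hydroxy-2-methylprop-1-enyl]-2-oxo-2,5-dihydrofuran-3-yl]methyl acetate | CC(=O)OCC1=C[C@@H](OC1=O)/C=C(/C)CO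
F10 | step 10 | [(5S)-5-[(Z)-2-methyl-3-oxoprop-1-enyl]-2-oxo-2,5-dihydrofuran-3-yl]methyl acetate | CC(=O)OCC1=C[C@@H](OC1=O)/C=C(/C)C=O
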